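Late times opened the meeting. The chair argued that each Vo makes one product and that Ve and Kj, being mirror images, end equal. Vo, the limiting reagent, is counted on Uj, which is half of the substrate charged, so Ve should level off at the equivalents of Vo divided by 4, as a fraction of Uj and Ju together.

| flask | Uj | Ju | Vo | Ul | temperature | remark | time |
|---|---|---|---|---|---|---|---|
| zeta | 0.20 M | 0.20 M | 0.80 equiv | 0.21 mol% | −25 °C | run made earlier |  |
| alpha | 0.20 M | 0.20 M | 0.80 equiv | 0.91 mol% | −14 °C | run made earlier |  |
| eta | 0.20 M | 0.20 M | 0.57 equiv | 0.65 mol% | −25 °C | run made earlier |  |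
| ochre | 0.20 M | 0.20 M | 0.400 equiv | 0.15 mol% | −20 °C |  | 3.0 h |
| green | 0.20 M | 0.20 M | 0.800 equiv | 0.65 mol% | −20 °C |  | 1.5 h |

| run | time / min | Ve / % | Uj / % |
|---|---|---|---|
| zeta | 4.00 | 0.2 | 50.3 |
| zeta | 6.00 | 0.4 | 49.1 |
| zeta | 10.0 | 1.7 | 48.7 |
| zeta | 15.0 | 1.9 | 48.0 |
| zeta | 25.0 | 3.0 | 46.6 |
| zeta | 50.0 | 5.1 | 45.2 |
| alpha | 8.00 | 7.4 | 42.4 |
| alpha | 15.0 | 10.9 | 38.7 |
| alpha | 25.0 | 13.2 | 35.1 |
| alpha | 30.0 | 15.1 | 33.8 |
| alpha | 40.0 | 16.6 | 31.9 |
| alpha | 50.0 | 15.7 | 30.2 |
| eta | 4.00 | 2.0 | 49.2 |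
| eta | 12.0 | 2.5 | 46.5 |
| eta | 20.0 | 4.4 | 45.1 |
| eta | 30.0 | 6.4 | 44.8 |
| eta | 50.0 | 9.4 | 41.3 |

(scatter of a reading: 0.5 percentage points)

* which one finishes higher in amount of Ve, in percent of the Uj and Ju together charged ("neither" within 2 percentage points) (ochre / green / neither)
* amount of Ve at the end, in percent of the Uj and Ju together charged, ochre
* amount of Ve at the end, in percent of the Uj and Ju together charged, green

- Ul is single-handed; Uj and Ju are mirror images of each other, charged as a racemate, each of them at the stated concentration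
- what was read earlier has a scatter of 0.5 percentage points, one standard deviation
- steps that have been proposed: Vo + Ul + Uj -> Ul + Ve; Vo + Ul + Ju -> Ul + Kj; Vo <-> Dz; Ve <-> Kj

The chair put that plateau at 10.0% for ochre and 20.0% for green. The second speaker took the plateau as the large term and asked for the correction alone. At eta's last reading, she said, one minus Ve over its plateau is 0.340, the gap. Taking Vo as pseudo-first-order, she proposed that a flask's gap is eta's gap raised to the ratio of doses, a dose being Ul loading times time, whatever the Vo charge.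

The third speaker doubted that this carries across temperature. Tried on alpha, at −14 °C against eta's −25 °C, it gives 15.6% against 15.7% read. On zeta it gives 5.88% against 5.1% read, with a scatter of 0.5 percentage points. The meeting accepted it.

The minuted reckoning gives ochre a gap of 0.408, so Ve 5.92%, and green a gap of 0.144, so Ve 17.1%.

The forecast, which takes the rate as roughly proportional to Ul times Vo and holds that “Green should finish well above ochre”, names green, with 3.5% for ochre and 15.5% for green. Both of its numbers lie lower than the reckoning's, though the choice is the same.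

    Vo + Ul + Uj → Ul + Ve (k = 0.930 /M²/s, Ea = 38.0 kJ/mol)
    Vo + Ul + Ju → Ul + Kj (k = 0.530 /M²/s, Ea = 44.0 kJ/mol)
    Vo ⇌ Dz (K = 0.590, k = 2.80 × 10⁻⁵ /s, Ea = 75.0 kJ/mol, ΔH = −24.0 kJ/mol)
    Ve ⇌ Kj (k = 1.20 × 10⁻⁴ /s, Ea = 75.0 kJ/mol)
    (constants at −20 °C)

Green ends at 16.8% and ochre at 5.67%, so green finishes higher. Read back, the gap is 0.160 in green against 0.144 reckoned, and 0.433 in ochre against 0.408. A neighbour of green charged with 2.6 mol% of Ul has its dose raised, so its reckoned gap is 4.26 × 10⁻⁴ and the reckoning puts Ve at 20.0%. That neighbour holds 20.9% of Ve, with Kj at 18.1% and Vo at 0.520% of its own charge.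

All runs are calculated for an exercise, and the scatter is random.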